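**Retrosynthetic overview**

- The last three steps only adjust oxygen substituents on a finished flavone: the C5 hydroxyl is released from its methyl ether, and the C3 methoxy group is made from C3–H by lithiation, borylation, oxidation and O-methylation.
- Feature used: C4 of ring C is a single carbonyl carbon held between C4a of ring A and C3, and O1 sits on C8a next to C4a. Ring C is therefore cut at C4a–C4, C4–C3 and O1–C2 into an ortho-iodophenol (ring A), carbon monoxide (C4) and a terminal aryl alkyne (C3, C2 and ring B).
- The iodophenol, 2-iodo-3,5,6-trimethoxyphenol, comes from 5-bromo-o-vanillin: Br to OMe, O-methylation, iodination ortho to the formyl group, then Baeyer–Villiger conversion of CHO into OH.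
- Ring order: rings A and B are bought as benzene rings; ring C is the only ring formed, in step 5.

Key step: step 5

Remark: atom labels (O1, C2 to C8a) and ring letters A, B, C follow flavone numbering; the target is achiral, so no step has to set a stereocentre.

**Route**

Step 1
Reactants: 1 5-bromo-2-hydroxy-3-methoxybenzaldehyde (5-bromo-o-vanillin)
Product: 2 2-hydroxy-3,5-dimethoxybenzaldehyde
Conditions: NaOMe (5 equiv, 25 wt% in MeOH), CuBr (10 mol%), EtOAc (cat.), DMF, 100 °C; then aq. HCl
Reagents that add atoms: sodium methoxide, [Na+].[O-]C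
Why: Ullmann-type copper-catalysed methoxylation of the aryl bromide should proceed cleanly because the sodium phenoxide formed first turns the ortho formyl group into a vinylogous carboxylate that methoxide does not attack, as is general for bromophenoxide aldehydes.

Step 2
Reactants: 2 2-hydroxy-3,5-dimethoxybenzaldehyde
Product: 3 2,3,5-trimethoxybenzaldehyde
Conditions: MeI, K2CO3, DMF, 40 °C
Reagents that add atoms: iodomethane, CI
Why: Williamson O-methylation (SN2 on iodomethane) of the only acidic site, the phenol.

Step 3
Reactants: 3 2,3,5-trimethoxybenzaldehyde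
Product: 4 2-iodo-3,5,6-trimethoxybenzaldehyde
Conditions: NIS (1.05 equiv), CF3CO2H (cat.), MeCN, 0 °C to rt, dark
Reagents that add atoms: N-iodosuccinimide, O=C1CCC(=O)N1I
Why: Electrophilic aromatic iodination (SEAr) should enter at C6 of 3, the only free position para to a methoxy group (the C3 one) and ortho to another, because the other free position C4 is para to the deactivating formyl group and crowded between two methoxy groups, the same preference that 3,5-dimethoxybenzaldehyde shows for its 2-position.

Step 4
Reactants: 4 2-iodo-3,5,6-trimethoxybenzaldehyde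
Product: 6 2-iodo-3,5,6-trimethoxyphenol, via aryl formate 5 (not isolated)
Conditions: mCPBA, CH2Cl2, 0 °C to rt; aq. Na2SO3/NaHCO3 wash; then K2CO3 (cat.), MeOH, rt
Reagents that add atoms: 3-chloroperoxybenzoic acid (mCPBA), OOC(=O)c1cccc(Cl)c1
Why: Baeyer–Villiger (Dakin-type) oxidation: the peracid adds to the aldehyde and the electron-rich aryl group bearing an ortho methoxy group migrates to oxygen to give formate 5, which base-catalysed methanolysis cleaves, while the sulfite wash returns any iodine oxidised by the peracid to the aryl iodide.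

Step 5
Reactants: 6 2-iodo-3,5,6-trimethoxyphenol; 7 1-ethynyl-2,4-dimethoxybenzene; 8 carbon monoxide
Product: 11 2-(2,4-dimethoxyphenyl)-5,7,8-trimethoxy-4H-chromen-4-one, via ortho-hydroxyaryl ynone 9 (not isolated), via diethylamino enaminone 10 (not isolated)
Conditions: PdCl2(PPh3)2 (5 mol%), CO (20 bar), Et2NH (solvent), 120 °C, autoclave
Reagents that add atoms: none
Why: Zerovalent palladium, formed from PdCl2(PPh3)2 under CO and amine, inserts into the C–I bond of 6 (the future C4a), CO inserts to give the aroyl complex of divalent palladium, and the amine-activated alkyne 7 is transferred to palladium and reductively eliminated as ynone 9, which forms C4a–C4 and C4–C3. Diethylamine then adds to the carbonyl-polarised triple bond of 9 at the aryl-bearing β-carbon (future C2) to give enaminone 10, and the C8a hydroxyl displaces the amine at that carbon by addition–elimination, forming O1–C2. The closest known reaction type is the palladium-catalysed carbonylative Sonogashira annulation of ortho-iodophenols with terminal alkynes to flavones. Ring C closes in the 6-endo mode (endo-trig on enaminone 10, equivalent to endo-dig on ynone 9), and no stereocentre is created. The step needs CO insertion before alkyne transfer and 6-endo instead of 5-exo closure (aurone): CO pressure, the copper-free catalyst and the electron-rich aryl group, which migrates readily to CO, favour the aroyl path, and enaminone 10 carries its leaving group only on C2, so the phenol oxygen can close only the six-membered ring.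

Step 6
Reactants: 11 2-(2,4-dimethoxyphenyl)-5,7,8-trimethoxy-4H-chromen-4-one
Product: 14 2-(2,4-dimethoxyphenyl)-3-hydroxy-5,7,8-trimethoxy-4H-chromen-4-one, via 3-lithioflavone 12 (not isolated), via flavone 3-boronate 13 (not isolated)
Conditions: LiN(iPr)2 (LDA, 1.5 equiv), THF, −78 °C; B(OMe)3, −78 °C to rt; then AcOH, 30% aq. H2O2, 0 °C to rt
Reagents that add atoms: hydrogen peroxide, OO
Why: Lithiation–borylation–oxidation: the amide base removes the C3–H of the chromone, which is acidified by the C4 carbonyl and O1, the vinyllithium is trapped by B(OMe)3, and hydroperoxide converts the C–B bond into C–OH by 1,2-migration from boron to oxygen.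

Step 7
Reactants: 14 2-(2,4-dimethoxyphenyl)-3-hydroxy-5,7,8-trimethoxy-4H-chromen-4-one
Product: 15 2-(2,4-dimethoxyphenyl)-3,5,7,8-tetramethoxy-4H-chromen-4-one
Conditions: MeI, K2CO3, acetone, reflux
Reagents that add atoms: iodomethane, CI
Why: Williamson O-methylation of the acidic flavonol 3-OH, the only free hydroxyl in the molecule.

Step 8
Reactants: 15 2-(2,4-dimethoxyphenyl)-3,5,7,8-tetramethoxy-4H-chromen-4-one
Product: 17 5-hydroxy-3,7,8,2',4'-pentamethoxyflavone [2-(2,4-dimethoxyphenyl)-5-hydroxy-3,7,8-trimethoxy-4H-chromen-4-one], via dichloroboron chelate 16 (not isolated)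
Conditions: BCl3 (1.5 equiv), CH2Cl2, −78 to 0 °C; then H2O
Reagents that add atoms: none
Why: Chelation-controlled Lewis acid ether cleavage: BCl3 bridges the C4 carbonyl oxygen and the peri C5 methoxy oxygen in a six-membered chelate, so chloride removes only that methyl group, the C3 ether offering only a less favourable five-membered chelate and the other ethers none, and the low temperature avoids Wessely–Moser isomerisation before water hydrolyses chelate 16.

**Compound list**

1 | 5-bromo-2-hydroxy-3-methoxybenzaldehyde (5-bromo-o-vanillin) | COc1cc(Br)cc(C=O)c1O | starting material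
2 | 2-hydroxy-3,5-dimethoxybenzaldehyde | COc1cc(OC)c(O)c(C=O)c1 | intermediate
3 | 2,3,5-trimethoxybenzaldehyde | COc1cc(OC)c(OC)c(C=O)c1 | intermediate
4 | 2-iodo-3,5,6-trimethoxybenzaldehyde | COc1cc(OC)c(I)c(C=O)c1OC | intermediate
5 | 2-iodo-3,5,6-trimethoxyphenyl formate (formed in the flask) | COc1cc(OC)c(I)c(OC=O)c1OC | intermediate
6 | 2-iodo-3,5,6-trimethoxyphenol | COc1cc(OC)c(I)c(O)c1OC | intermediate
7 | 1-ethynyl-2,4-dimethoxybenzene | C#Cc1ccc(OC)cc1OC | starting material
8 | carbon monoxide | [C-]#[O+] | starting material
9 | 3-(2,4-dimethoxyphenyl)-1-(2-hydroxy-3,4,6-trimethoxyphenyl)prop-2-yn-1-one (formed in the flask) | COc1ccc(C#CC(=O)c2c(O)c(OC)c(OC)cc2OC)c(OC)c1 | intermediate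
10 | 3-(diethylamino)-3-(2,4-dimethoxyphenyl)-1-(2-hydroxy-3,4,6-trimethoxyphenyl)prop-2-en-1-one (formed in the flask; E isomer drawn, the push–pull double bond is configurationally labile and its geometry has no consequence) | CCN(CC)/C(=C/C(=O)c1c(O)c(OC)c(OC)cc1OC)c1ccc(OC)cc1OC | intermediate
11 | 2-(2,4-dimethoxyphenyl)-5,7,8-trimethoxy-4H-chromen-4-one | COc1ccc(-c2cc(=O)c3c(OC)cc(OC)c(OC)c3o2)c(OC)c1 | intermediate
12 | [2-(2,4-dimethoxyphenyl)-5,7,8-trimethoxy-4-oxo-4H-chromen-3-yl]lithium (formed in the flask) | COc1ccc(-c2oc3c(OC)c(OC)cc(OC)c3c(=O)c2[Li])c(OC)c1 | intermediate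
13 | dimethyl [2-(2,4-dimethoxyphenyl)-5,7,8-trimethoxy-4-oxo-4H-chromen-3-yl]boronate (formed in the flask) | COB(OC)c1c(-c2ccc(OC)cc2OC)oc2c(OC)c(OC)cc(OC)c2c1=O | intermediate
14 | 2-(2,4-dimethoxyphenyl)-3-hydroxy-5,7,8-trimethoxy-4H-chromen-4-one | COc1ccc(-c2oc3c(OC)c(OC)cc(OC)c3c(=O)c2O)c(OC)c1 | intermediate
15 | 2-(2,4-dimethoxyphenyl)-3,5,7,8-tetramethoxy-4H-chromen-4-one | COc1ccc(-c2oc3c(OC)c(OC)cc(OC)c3c(=O)c2OC)c(OC)c1 | intermediate
16 | 5-(dichloroboryloxy)-2-(2,4-dimethoxyphenyl)-3,7,8-trimethoxy-4H-chromen-4-one (boron chelated by the C4 carbonyl oxygen; formed in the flask) | COc1ccc(-c2oc3c(OC)c(OC)cc(OB(Cl)Cl)c3c(=O)c2OC)c(OC)c1 | intermediate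
17 | 5-hydroxy-3,7,8,2',4'-pentamethoxyflavone | COc1ccc(-c2oc3c(OC)c(OC)cc(O)c3c(=O)c2OC)c(OC)c1 | target

**Step count and risks**

Total step count: 8.
Longest linear sequence: 8 steps (1 to 17; 7 and 8 enter at step 5).

Steps most likely to fail:

1. Step 5 (key step). Diethylamine may intercept the aroyl complex of divalent palladium faster than the alkyne does (aminocarbonylation to the diethylamide). Oxidative addition into the electron-rich C–I bond flanked by OH and OMe may be slow. Coupling without CO insertion would lead on to a 2-arylbenzofuran. The fallback makes the same ynone without palladium or CO, sets out from 6 and 7 and comes back to the route at 11.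
   - Alkyne 7 is lithiated (n-BuLi, THF, −78 °C) and acylated with N-methoxy-N-methylcarbamoyl chloride to give N-methoxy-N-methyl-3-(2,4-dimethoxyphenyl)prop-2-ynamide F1.
   - Iodophenol 6 is deprotonated with MeMgCl and then subjected to iodine–magnesium exchange with i-PrMgCl·LiCl (THF, −20 °C) to give chloromagnesium 2-(chloromagnesio)-3,5,6-trimethoxyphenoxide F2.
   - F2 is added to F1 (ketone synthesis from an N-methoxy-N-methylamide); cold aqueous NH4Cl work-up should release ynone 9.
   - Crude 9 is closed with Et2NH in EtOH through enaminone 10 to flavone 11.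

2. Step 6. The 3-lithiochromone may open ring C by β-elimination of the C8a phenoxide. The base may also metalate an aryl C–H flanked by two methoxy groups, and the electron-rich rings may be attacked during the peroxide oxidation. The fallback replaces deprotonation by electrophilic oxidation of the C2=C3 bond, sets out from 11 and comes back at 14. Dimethyldioxirane (acetone/CH2Cl2, 0 °C) should epoxidise the enol ether double bond to 2-(2,4-dimethoxyphenyl)-2,3-epoxy-5,7,8-trimethoxychroman-4-one F3. Catalytic p-TsOH in CH2Cl2 then opens the epoxide at C2 (cation stabilised by O1 and ring B), and loss of H3 gives flavonol 14.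

3. Step 4. The peracid may oxidise the electron-rich aryl iodide at iodine, addition to the formyl group between I and OMe may be slow, and hydride instead of aryl migration would give the benzoic acid. The fallback introduces iodine only after the phenol exists, by directed ortho-metalation, sets out from 3 and comes back at 6. It also no longer depends on the site selectivity of step 3.
   - Baeyer–Villiger oxidation of 3 (mCPBA, CH2Cl2) gives 2,3,5-trimethoxyphenyl formate F4, and methanolysis (K2CO3, MeOH) gives 2,3,5-trimethoxyphenol F5.
   - MOMCl and iPr2NEt in CH2Cl2 give 1,2,5-trimethoxy-3-(methoxymethoxy)benzene F6.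
   - n-BuLi in THF at 0 °C should remove the proton between the methoxymethoxy group and the neighbouring methoxy group, the acetal oxygen guiding the base, to give 2-lithio-1,4,5-trimethoxy-3-(methoxymethoxy)benzene F7.
   - Iodine at −78 °C gives 2-iodo-1,4,5-trimethoxy-3-(methoxymethoxy)benzene F8.
   - Dilute HCl in MeOH at rt removes the acetal and gives 6.

Further compounds
F1 | step 5 | N-methoxy-N-methyl-3-(2,4-dimethoxyphenyl)prop-2-ynamide | CON(C)C(=O)C#Cc1ccc(OC)cc1OC
F2 | step 5 | chloromagnesium 2-(chloromagnesio)-3,5,6-trimethoxyphenoxide | COc1cc(OC)c([Mg]Cl)c(O[Mg]Cl)c1OC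
F3 | step 6 | 2-(2,4-dimethoxyphenyl)-2,3-epoxy-5,7,8-trimethoxychroman-4-one (racemic; the epoxide is necessarily cis-fused) | COc1ccc(C23OC2C(=O)c2c(OC)cc(OC)c(OC)c2O3)c(OC)c1
F4 | step 4 | 2,3,5-trimethoxyphenyl formate | COc1cc(OC)c(OC)c(OC=O)c1
F5 | step 4 | 2,3,5-trimethoxyphenol | COc1cc(O)c(OC)c(OC)c1
F6 | step 4 | 1,2,5-trimethoxy-3-(methoxymethoxy)benzene | COCOc1cc(OC)cc(OC)c1OC
F7 | step 4 | 2-lithio-1,4,5-trimethoxy-3-(methoxymethoxy)benzene | COCOc1c([Li])c(OC)cc(OC)c1OC
F8 | step 4 | 2-iodo-1,4,5-trimethoxy-3-(methoxymethoxy)benzene | COCOc1c(I)c(OC)cc(OC)c1OC
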